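**Strategy.** The cyclohexene ring is cut at C5 (benzofuranone numbering), the ring carbon that carries the (S)-hydroxypentyl chain and lies between the acetoxy carbon C4 and the alkene carbon C6. Removing C5 leaves a (4S)-4-silyloxy-2-(silyloxymethyl)cyclopent-2-enone. The key step puts C5 back by inserting the carbon of a citronellic-acid-derived (S)-diazoalkane between the enone carbonyl and its α-alkenyl carbon; this enlarges the five-membered ring to the six-membered one and joins both chiral fragments in one operation. The bought silyloxy stereocentre (C7a) then relays C3a (anti Michael addition to a 3-nitroacrylate, a masked α-acrylate unit) and C4 (hindered hydride, cis).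

Key step: step 8

Remark: (S)-citronellic acid, (4S)-4-(tert-butyldimethylsilyloxy)cyclopent-2-enone and methyl acrylate are taken as commercial; TBS = tert-butyldimethylsilyl, TBDPS = tert-butyldiphenylsilyl; the configuration at the nitro-ester α-carbon of 18–22 is not controlled and is erased in step 12.

Step 1
Reactants: 1 (4S)-4-[(TBS)oxy]cyclopent-2-en-1-one
Product: 2 (4S)-4-[(TBS)oxy]-2-(hydroxymethyl)cyclopent-2-en-1-one
Conditions: HCHO (37% aq.), imidazole (0.3 equiv), THF/H2O, rt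
Reagents that add atoms: formaldehyde C=O
Why: Morita–Baylis–Hillman reaction: reversible conjugate addition of imidazole gives an enolate that adds to formaldehyde through C2, and loss of the catalyst restores the enone, the C4 stereocentre not being involved.

Step 2
Reactants: 2 (4S)-4-[(TBS)oxy]-2-(hydroxymethyl)cyclopent-2-en-1-one
Product: 3 (4S)-4-[(TBS)oxy]-2-{[(TBS)oxy]methyl}cyclopent-2-en-1-one
Conditions: TBSCl, imidazole, CH2Cl2, 0 °C → rt
Reagents that add atoms: tert-butyldimethylsilyl chloride CC(C)(C)[Si](C)(C)Cl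
Why: Silylation of the primary allylic alcohol (imidazole-assisted silyl transfer) masks the hydroxyl against the diazoalkane and the amide base used later.

Step 3
Reactants: 4 (3S)-3,7-dimethyloct-6-enoic acid ((S)-citronellic acid)
Product: 7 methyl N-[(2S)-2,6-dimethylhept-5-en-1-yl]carbamate, via acyl azide 5 (not isolated), via isocyanate 6 (not isolated)
Conditions: DPPA, Et3N, toluene, rt → 80 °C; then MeOH, 70 °C
Reagents that add atoms: diphenylphosphoryl azide [N-]=[N+]=NP(=O)(Oc1ccccc1)Oc1ccccc1; methanol CO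
Why: Curtius rearrangement: the acyl azide loses N2 with 1,2-shift of the CH2 group to nitrogen (the stereocentre is one carbon away and untouched) and methanol adds to the isocyanate, so that the former C2 of the acid now carries nitrogen and can become the diazo carbon.

Step 4
Reactants: 7 methyl N-[(2S)-2,6-dimethylhept-5-en-1-yl]carbamate
Product: 9 methyl N-[(2S)-5-hydroxy-2-methylpentyl]carbamate, via aldehyde 8 (not isolated)
Conditions: O3, CH2Cl2/MeOH, −78 °C; Me2S; then NaBH4, 0 °C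
Reagents that add atoms: ozone [O-][O+]=O
Why: Ozonolysis cleaves the electron-rich trisubstituted alkene (the carbamate is inert), and borohydride reduces the aldehyde to the primary alcohol that ends as the free hydroxyl of the target.

Step 5
Reactants: 9 methyl N-[(2S)-5-hydroxy-2-methylpentyl]carbamate
Product: 10 methyl N-[(2S)-5-[(TBDPS)oxy]-2-methylpentyl]carbamate
Conditions: TBDPSCl, imidazole, DMF, rt
Reagents that add atoms: tert-butyldiphenylsilyl chloride CC(C)(C)[Si](Cl)(c1ccccc1)c1ccccc1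
Why: Silylation; the primary TBDPS ether is chosen because it should survive the later removal of the TBS ethers with aqueous HF.

Step 6
Reactants: 10 methyl N-[(2S)-5-[(TBDPS)oxy]-2-methylpentyl]carbamate
Product: 11 methyl N-[(2S)-5-[(TBDPS)oxy]-2-methylpentyl]-N-nitrosocarbamate
Conditions: NaNO2, Ac2O/AcOH, 0 °C
Reagents that add atoms: sodium nitrite [Na+].[O-]N=O
Why: N-Nitrosation of the carbamate nitrogen by the nitrosonium equivalent formed from nitrite in AcOH/Ac2O gives the classical base-labile diazoalkane precursor.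

Step 7
Reactants: 12 methyl acrylate
Product: 14 methyl (E)-3-nitroprop-2-enoate, via iodonitro ester 13 (not isolated)
Conditions: N2O4, I2, Et2O, 0 °C; then NaOAc, Et2O, 0 °C
Reagents that add atoms: dinitrogen tetroxide [O-][N+](=O)[N+](=O)[O-]
Why: Addition of NO2 and iodine across the acrylate (nitro at the β-carbon) followed by acetate-induced loss of HI gives the (E)-nitroalkene, a known preparation of 3-nitroacrylates.

Step 8
Reactants: 3 (4S)-4-[(TBS)oxy]-2-{[(TBS)oxy]methyl}cyclopent-2-en-1-one; 11 methyl N-[(2S)-5-[(TBDPS)oxy]-2-methylpentyl]-N-nitrosocarbamate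
Product: 17 (5R)-5-[(TBS)oxy]-3-{[(TBS)oxy]methyl}-2-[(2S)-5-[(TBDPS)oxy]pentan-2-yl]cyclohex-2-en-1-one, via diazoalkane 15 (not isolated), via skipped enone 16 (not isolated)
Conditions: 11, KOH (40% aq.)/toluene, 0 °C, organic layer dried over KOH; added (1.5 equiv) to 3, Sc(OTf)3 (10 mol%), toluene, −78 °C; then DBU (0.3 equiv), −40 → 0 °C
Reagents that add atoms: none
Why: Sc(OTf)3 activates the C1 carbonyl of 3 for attack by the nucleophilic diazo carbon of 15 (formed in the flask by base cleavage of the N-nitrosocarbamate), and the β-oxido diazonium betaine loses N2 with 1,2-shift of the alkenyl carbon C2 onto the new carbon, so that CH(R) is inserted between C1 and C2 and the cyclopentenone becomes cyclohex-3-enone 16 (Tiffeneau–Demjanov-type diazoalkane homologation). The closest known reactions are the Sc(OTf)3-catalysed ring homologation of cycloalkanones with non-stabilised diazoalkanes and the Lewis-acid-promoted diazomethane homologation of cyclic enones, which proceeds by vinyl migration to β,γ-unsaturated ketones. No ring is closed from an open chain: the existing five-membered ring is enlarged by one carbon through the 1,2-shift, and catalytic DBU then moves the C3=C4 double bond into conjugation (γ-protonation of the dienolate) to give the tetrasubstituted enone 17. The new stereocentre at C2 of 16 is of no consequence because it becomes sp2 in 17, while the silyloxy stereocentre and the side-chain stereocentre (never the diazo carbon itself) are untouched. The step needs 1,2-addition to C=O rather than dipolar cycloaddition or conjugate addition to the C=C, which the α-substituent, the neighbouring silyloxy group and Lewis-acid activation at −78 °C should secure, and alkenyl rather than C5-methylene migration, which the higher migratory aptitude of the sp2 carbon and the inductive deactivation of C5 by the β-silyloxy group should secure.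

Step 9
Reactants: 17 (5R)-5-[(TBS)oxy]-3-{[(TBS)oxy]methyl}-2-[(2S)-5-[(TBDPS)oxy]pentan-2-yl]cyclohex-2-en-1-one; 14 methyl (E)-3-nitroprop-2-enoate
Product: 18 methyl 2-[(1S,6R)-6-[(TBS)oxy]-4-{[(TBS)oxy]methyl}-2-oxo-3-[(2S)-5-[(TBDPS)oxy]pentan-2-yl]cyclohex-3-en-1-yl]-3-nitropropanoate (chain at C1 trans to the C6 silyl ether; both epimers at the propanoate C2)
Conditions: LDA, THF, −78 °C; 14, −78 °C; AcOH quench at −78 °C
Reagents that add atoms: none
Why: Kinetic deprotonation at C6, the only α-position that bears hydrogen, gives the cross-conjugated lithium enolate, which undergoes Michael addition to the ester-bearing carbon of the nitroalkene (β to nitro) from the face anti to the neighbouring C5 silyloxy group, setting the trans relation of the future C3a and C7a; the nitronate is protonated on quench.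

Step 10
Reactants: 18 methyl 2-[(1S,6R)-6-[(TBS)oxy]-4-{[(TBS)oxy]methyl}-2-oxo-3-[(2S)-5-[(TBDPS)oxy]pentan-2-yl]cyclohex-3-en-1-yl]-3-nitropropanoate
Product: 20 methyl 2-[(1R,2S,6R)-2-(acetyloxy)-6-[(TBS)oxy]-4-{[(TBS)oxy]methyl}-3-[(2S)-5-[(TBDPS)oxy]pentan-2-yl]cyclohex-3-en-1-yl]-3-nitropropanoate (acetoxy cis to the C1 chain), via allylic alcohol 19 (not isolated)
Conditions: L-Selectride (2.5 equiv), THF, −78 °C; AcOH, −78 °C; then Ac2O, DMAP, pyridine, CH2Cl2, 0 °C
Reagents that add atoms: acetic anhydride CC(=O)OC(C)=O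
Why: The bulky hydride attacks the hindered β,β-disubstituted enone 1,2 and anti to the adjacent C1 side chain (steric approach control, as with 2-alkylcyclohexanones), which sets the carbinol cis to that chain while the nitro group sits protected as its nitronate, and immediate acetylation prevents γ-lactonisation of the cis-alcohol onto the ester.

Step 11
Reactants: 20 methyl 2-[(1R,2S,6R)-2-(acetyloxy)-6-[(TBS)oxy]-4-{[(TBS)oxy]methyl}-3-[(2S)-5-[(TBDPS)oxy]pentan-2-yl]cyclohex-3-en-1-yl]-3-nitropropanoate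
Product: 22 [(3aS,4S,7aR)-6-(hydroxymethyl)-3-(nitromethyl)-2-oxo-5-[(2S)-5-[(TBDPS)oxy]pentan-2-yl]-2,3,3a,4,7,7a-hexahydro-1-benzofuran-4-yl] acetate (trans-fused lactone; C3 epimers), via diol ester 21 (not isolated)
Conditions: HF (48% aq.), MeCN, 0 °C → rt; then CSA (cat.), toluene, 50 °C
Reagents that add atoms: none
Why: Aqueous HF cleaves both TBS ethers but not the primary TBDPS ether, and acid-catalysed acyl substitution (5-exo-trig) closes the γ-lactone onto the only hydroxyl that can reach the ester in a five-membered ring, the one trans to the chain, the cis oxygen being acetylated and the primary allylic hydroxyl needing an eight-membered ring.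

Step 12
Reactants: 22 [(3aS,4S,7aR)-6-(hydroxymethyl)-3-(nitromethyl)-2-oxo-5-[(2S)-5-[(TBDPS)oxy]pentan-2-yl]-2,3,3a,4,7,7a-hexahydro-1-benzofuran-4-yl] acetate
Product: 23 [(3aS,4S,7aR)-6-(hydroxymethyl)-3-methylidene-2-oxo-5-[(2S)-5-[(TBDPS)oxy]pentan-2-yl]-2,3,3a,4,7,7a-hexahydro-1-benzofuran-4-yl] acetate
Conditions: DBU (1.2 equiv), CH2Cl2, 0 °C
Reagents that add atoms: none
Why: E1cB elimination of nitrite from the lactone enolate (loss of HNO2 from a β-nitro carbonyl compound) unveils the exocyclic methylene and erases the uncontrolled stereocentre.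

Step 13
Reactants: 23 [(3aS,4S,7aR)-6-(hydroxymethyl)-3-methylidene-2-oxo-5-[(2S)-5-[(TBDPS)oxy]pentan-2-yl]-2,3,3a,4,7,7a-hexahydro-1-benzofuran-4-yl] acetate
Product: 24 {(3aS,4S,7aR)-4-(acetyloxy)-3-methylidene-2-oxo-5-[(2S)-5-[(TBDPS)oxy]pentan-2-yl]-2,3,3a,4,7,7a-hexahydro-1-benzofuran-6-yl}methyl 2-methylprop-2-enoate
Conditions: methacrylic anhydride, Et3N, DMAP (cat.), CH2Cl2, 0 °C
Reagents that add atoms: methacrylic anhydride C=C(C)C(=O)OC(=O)C(C)=C
Why: DMAP-catalysed acylation of the only free hydroxyl, the primary allylic one.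

Step 14
Reactants: 24 {(3aS,4S,7aR)-4-(acetyloxy)-3-methylidene-2-oxo-5-[(2S)-5-[(TBDPS)oxy]pentan-2-yl]-2,3,3a,4,7,7a-hexahydro-1-benzofuran-6-yl}methyl 2-methylprop-2-enoate
Product: 25 {(3aS,4S,7aR)-4-(acetyloxy)-5-[(2S)-5-hydroxypentan-2-yl]-3-methylidene-2-oxo-2,3,3a,4,7,7a-hexahydro-1-benzofuran-6-yl}methyl 2-methylprop-2-enoate (CNP0114085.1)
Conditions: HF·pyridine, pyridine/THF, 0 °C → rt
Reagents that add atoms: none
Why: Fluoride-driven Si–O cleavage under buffered acidic conditions removes the TBDPS ether without touching the acetate, the methacrylate or the Michael-acceptor lactone.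

**Compound list**

1 | (4S)-4-[(tert-butyldimethylsilyl)oxy]cyclopent-2-en-1-one | O=C1C[C@H](O[Si](C)(C)C(C)(C)C)C=C1 | starting material
2 | (4S)-4-[(tert-butyldimethylsilyl)oxy]-2-(hydroxymethyl)cyclopent-2-en-1-one | O=C1C[C@H](O[Si](C)(C)C(C)(C)C)C=C1CO | intermediate
3 | (4S)-4-[(tert-butyldimethylsilyl)oxy]-2-{[(tert-butyldimethylsilyl)oxy]methyl}cyclopent-2-en-1-one | O=C1C[C@H](O[Si](C)(C)C(C)(C)C)C=C1CO[Si](C)(C)C(C)(C)C | intermediate
4 | (3S)-3,7-dimethyloct-6-enoic acid ((S)-citronellic acid) | OC(=O)C[C@@H](C)CCC=C(C)C | starting material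
5 | (3S)-3,7-dimethyloct-6-enoyl azide | [N-]=[N+]=NC(=O)C[C@@H](C)CCC=C(C)C | intermediate
6 | (6S)-7-isocyanato-2,6-dimethylhept-2-ene | O=C=NC[C@@H](C)CCC=C(C)C | intermediate
7 | methyl N-[(2S)-2,6-dimethylhept-5-en-1-yl]carbamate | COC(=O)NC[C@@H](C)CCC=C(C)C | intermediate
8 | methyl N-[(2S)-2-methyl-5-oxopentyl]carbamate | COC(=O)NC[C@@H](C)CCC=O | intermediate
9 | methyl N-[(2S)-5-hydroxy-2-methylpentyl]carbamate | COC(=O)NC[C@@H](C)CCCO | intermediate
10 | methyl N-[(2S)-5-[(tert-butyldiphenylsilyl)oxy]-2-methylpentyl]carbamate | COC(=O)NC[C@@H](C)CCCO[Si](c1ccccc1)(c1ccccc1)C(C)(C)C | intermediate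
11 | methyl N-[(2S)-5-[(tert-butyldiphenylsilyl)oxy]-2-methylpentyl]-N-nitrosocarbamate | COC(=O)N(N=O)C[C@@H](C)CCCO[Si](c1ccccc1)(c1ccccc1)C(C)(C)C | intermediate
12 | methyl acrylate (methyl prop-2-enoate) | C=CC(=O)OC | starting material
13 | methyl 2-iodo-3-nitropropanoate (racemic) | COC(=O)C(I)C[N+](=O)[O-] | intermediate
14 | methyl (E)-3-nitroprop-2-enoate | COC(=O)/C=C/[N+](=O)[O-] | intermediate
15 | tert-butyl{[(4S)-5-diazo-4-methylpentyl]oxy}diphenylsilane | [N-]=[N+]=C[C@@H](C)CCCO[Si](c1ccccc1)(c1ccccc1)C(C)(C)C | intermediate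
16 | (5S)-5-[(tert-butyldimethylsilyl)oxy]-3-{[(tert-butyldimethylsilyl)oxy]methyl}-2-[(2S)-5-[(tert-butyldiphenylsilyl)oxy]pentan-2-yl]cyclohex-3-en-1-one (C2 epimers) | O=C1C[C@H](O[Si](C)(C)C(C)(C)C)C=C(CO[Si](C)(C)C(C)(C)C)C1[C@@H](C)CCCO[Si](c1ccccc1)(c1ccccc1)C(C)(C)C | intermediate
17 | (5R)-5-[(tert-butyldimethylsilyl)oxy]-3-{[(tert-butyldimethylsilyl)oxy]methyl}-2-[(2S)-5-[(tert-butyldiphenylsilyl)oxy]pentan-2-yl]cyclohex-2-en-1-one | O=C1C[C@H](O[Si](C)(C)C(C)(C)C)CC(CO[Si](C)(C)C(C)(C)C)=C1[C@@H](C)CCCO[Si](c1ccccc1)(c1ccccc1)C(C)(C)C | intermediate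
18 | methyl 2-[(1S,6R)-6-[(tert-butyldimethylsilyl)oxy]-4-{[(tert-butyldimethylsilyl)oxy]methyl}-2-oxo-3-[(2S)-5-[(tert-butyldiphenylsilyl)oxy]pentan-2-yl]cyclohex-3-en-1-yl]-3-nitropropanoate (propanoate C2 epimers) | O=C1[C@@H](C(C[N+](=O)[O-])C(=O)OC)[C@H](O[Si](C)(C)C(C)(C)C)CC(CO[Si](C)(C)C(C)(C)C)=C1[C@@H](C)CCCO[Si](c1ccccc1)(c1ccccc1)C(C)(C)C | intermediate
19 | methyl 2-[(1R,2S,6R)-2-hydroxy-6-[(tert-butyldimethylsilyl)oxy]-4-{[(tert-butyldimethylsilyl)oxy]methyl}-3-[(2S)-5-[(tert-butyldiphenylsilyl)oxy]pentan-2-yl]cyclohex-3-en-1-yl]-3-nitropropanoate (2-OH cis to the C1 chain) | O[C@H]1[C@@H](C(C[N+](=O)[O-])C(=O)OC)[C@H](O[Si](C)(C)C(C)(C)C)CC(CO[Si](C)(C)C(C)(C)C)=C1[C@@H](C)CCCO[Si](c1ccccc1)(c1ccccc1)C(C)(C)C | intermediate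
20 | methyl 2-[(1R,2S,6R)-2-(acetyloxy)-6-[(tert-butyldimethylsilyl)oxy]-4-{[(tert-butyldimethylsilyl)oxy]methyl}-3-[(2S)-5-[(tert-butyldiphenylsilyl)oxy]pentan-2-yl]cyclohex-3-en-1-yl]-3-nitropropanoate | CC(=O)O[C@H]1[C@@H](C(C[N+](=O)[O-])C(=O)OC)[C@H](O[Si](C)(C)C(C)(C)C)CC(CO[Si](C)(C)C(C)(C)C)=C1[C@@H](C)CCCO[Si](c1ccccc1)(c1ccccc1)C(C)(C)C | intermediate
21 | methyl 2-[(1S,2S,6R)-2-(acetyloxy)-6-hydroxy-4-(hydroxymethyl)-3-[(2S)-5-[(tert-butyldiphenylsilyl)oxy]pentan-2-yl]cyclohex-3-en-1-yl]-3-nitropropanoate | CC(=O)O[C@H]1[C@@H](C(C[N+](=O)[O-])C(=O)OC)[C@H](O)CC(CO)=C1[C@@H](C)CCCO[Si](c1ccccc1)(c1ccccc1)C(C)(C)C | intermediate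
22 | [(3aS,4S,7aR)-6-(hydroxymethyl)-3-(nitromethyl)-2-oxo-5-[(2S)-5-[(tert-butyldiphenylsilyl)oxy]pentan-2-yl]-2,3,3a,4,7,7a-hexahydro-1-benzofuran-4-yl] acetate (C3 epimers) | CC(=O)O[C@H]1[C@H]2C(C[N+](=O)[O-])C(=O)O[C@@H]2CC(CO)=C1[C@@H](C)CCCO[Si](c1ccccc1)(c1ccccc1)C(C)(C)C | intermediate
23 | [(3aS,4S,7aR)-6-(hydroxymethyl)-3-methylidene-2-oxo-5-[(2S)-5-[(tert-butyldiphenylsilyl)oxy]pentan-2-yl]-2,3,3a,4,7,7a-hexahydro-1-benzofuran-4-yl] acetate | CC(=O)O[C@H]1[C@H]2C(=C)C(=O)O[C@@H]2CC(CO)=C1[C@@H](C)CCCO[Si](c1ccccc1)(c1ccccc1)C(C)(C)C | intermediate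
24 | {(3aS,4S,7aR)-4-(acetyloxy)-3-methylidene-2-oxo-5-[(2S)-5-[(tert-butyldiphenylsilyl)oxy]pentan-2-yl]-2,3,3a,4,7,7a-hexahydro-1-benzofuran-6-yl}methyl 2-methylprop-2-enoate | CC(=O)O[C@H]1[C@H]2C(=C)C(=O)O[C@@H]2CC(COC(=O)C(C)=C)=C1[C@@H](C)CCCO[Si](c1ccccc1)(c1ccccc1)C(C)(C)C | intermediate
25 | {(3aS,4S,7aR)-4-(acetyloxy)-5-[(2S)-5-hydroxypentan-2-yl]-3-methylidene-2-oxo-2,3,3a,4,7,7a-hexahydro-1-benzofuran-6-yl}methyl 2-methylprop-2-enoate | C=C(C)C(=O)OCC1=C([C@@H](C)CCCO)[C@@H](OC(C)=O)[C@H]2C(=C)C(=O)O[C@@H]2C1 | target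

**Totals.** 14 steps in all. Longest linear sequence: 11 steps (steps 3–6 and 8–14, from (S)-citronellic acid).

**Steps most likely to fail**

Step 8 (key step). The non-stabilised diazoalkane may be lost by 1,2-hydride shift, or may add to the C=C (pyrazoline or cyclopropane) instead of the carbonyl. The C5 methylene may migrate in place of the alkenyl carbon. Siloxide may be expelled from the dienolate during conjugation, leading to aromatisation. Fallback, setting out from 15 and 3 and returning at 17: diazoalkane 15 is C-acylated with allyl chloroformate (Et3N, Et2O, −20 °C) to the isolable, acceptor-stabilised allyl (3S)-6-[(tert-butyldiphenylsilyl)oxy]-2-diazo-3-methylhexanoate F1. BF3·OEt2-promoted homologation of 3 with F1 (CH2Cl2, −78 °C; the same 1,2-addition and alkenyl shift, known for α-alkyl-α-diazo esters with cyclic ketones) should give allyl (4S)-4-[(TBS)oxy]-2-{[(TBS)oxy]methyl}-6-oxo-1-[(2S)-5-[(TBDPS)oxy]pentan-2-yl]cyclohex-2-ene-1-carboxylate F2. Pd(PPh3)4/morpholine (THF, rt; Tsuji–Trost deallylation with decarboxylation) then removes the activating ester to give 16, which is conjugated as before to 17.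

Step 9. The lithium enolate may expel the neighbouring silyloxy group (aromatisation), the nitronate may add a second time to the enone (bicyclo[2.2.2]octanone), or the acceptor may polymerise before C–C bond formation. Fallback, setting out from 17 and returning at 18: the enolate is trapped as it forms (LDA in the presence of TMSCl, THF, −78 °C) as the neutral 2-silyloxy diene (6R)-6-[(TBS)oxy]-4-{[(TBS)oxy]methyl}-3-[(2S)-5-[(TBDPS)oxy]pentan-2-yl]-2-[(trimethylsilyl)oxy]cyclohexa-1,3-diene F3. A Lewis-acid-mediated Mukaiyama–Michael addition of F3 to 14 (TiCl2(OiPr)2, CH2Cl2, −78 °C, mild fluoride work-up of the silyl nitronate) should then give 18 without a free enolate ever being present.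

Step 10. The very hindered carbonyl may be attacked from the wrong face or react too slowly, conjugate reduction may compete, or the cis-alkoxide may lactonise onto the methyl ester before acetylation. Fallback, setting out from 18 and returning at 20: Luche reduction (NaBH4, CeCl3·7H2O, MeOH, −78 °C) should deliver, by axial attack of the small hydride, the epimeric methyl 2-[(1R,2R,6R)-2-hydroxy-6-[(TBS)oxy]-4-{[(TBS)oxy]methyl}-3-[(2S)-5-[(TBDPS)oxy]pentan-2-yl]cyclohex-3-en-1-yl]-3-nitropropanoate F4 (hydroxyl trans to the chain, not prone to lactonise). Mitsunobu inversion with acetic acid (PPh3, DIAD, toluene, 0 °C → rt) should then give acetate 20 directly.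

**Further compounds**

F1 | step 8 | allyl (3S)-6-[(tert-butyldiphenylsilyl)oxy]-2-diazo-3-methylhexanoate | C=CCOC(=O)C(=[N+]=[N-])[C@@H](C)CCCO[Si](c1ccccc1)(c1ccccc1)C(C)(C)C
F2 | step 8 | allyl (4S)-4-[(tert-butyldimethylsilyl)oxy]-2-{[(tert-butyldimethylsilyl)oxy]methyl}-6-oxo-1-[(2S)-5-[(tert-butyldiphenylsilyl)oxy]pentan-2-yl]cyclohex-2-ene-1-carboxylate (C1 epimers) | C=CCOC(=O)C1([C@@H](C)CCCO[Si](c2ccccc2)(c2ccccc2)C(C)(C)C)C(=O)C[C@H](O[Si](C)(C)C(C)(C)C)C=C1CO[Si](C)(C)C(C)(C)C
F3 | step 9 | (6R)-6-[(tert-butyldimethylsilyl)oxy]-4-{[(tert-butyldimethylsilyl)oxy]methyl}-3-[(2S)-5-[(tert-butyldiphenylsilyl)oxy]pentan-2-yl]-2-[(trimethylsilyl)oxy]cyclohexa-1,3-diene | C[Si](C)(C)OC1=C[C@H](O[Si](C)(C)C(C)(C)C)CC(CO[Si](C)(C)C(C)(C)C)=C1[C@@H](C)CCCO[Si](c1ccccc1)(c1ccccc1)C(C)(C)C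
F4 | step 10 | methyl 2-[(1R,2R,6R)-2-hydroxy-6-[(tert-butyldimethylsilyl)oxy]-4-{[(tert-butyldimethylsilyl)oxy]methyl}-3-[(2S)-5-[(tert-butyldiphenylsilyl)oxy]pentan-2-yl]cyclohex-3-en-1-yl]-3-nitropropanoate | O[C@@H]1[C@@H](C(C[N+](=O)[O-])C(=O)OC)[C@H](O[Si](C)(C)C(C)(C)C)CC(CO[Si](C)(C)C(C)(C)C)=C1[C@@H](C)CCCO[Si](c1ccccc1)(c1ccccc1)C(C)(C)C
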